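Assumption: the target has no stereocentre and no stereogenic double bond (the prenyl alkene carries two identical methyl groups), so it is achiral and no enantiocontrol is needed; stereocentres in intermediates are racemic and are erased later.

**Retrosynthetic overview**
- Target ← bis-MOM ether ← 5-bromobenzofuran (Br/Li exchange, prenyl bromide); the phenols are freed last.
- Furan ring (the only ring formed; both benzene rings are bought) ← O-methylation of a 2-arylbenzofuran-3(2H)-one ← 5-exo-tet closure of an α-bromo-2'-hydroxydeoxybenzoin.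
- Deoxybenzoin ← β-keto ester (Krapcho) ← crossed Claisen condensation of an arylacetate enolate (ring B) with a benzoate (ring A); this makes the furan C2–C3 bond.
- Ring A ester ← methyl 2,4-dihydroxybenzoate (bromination, 4-O-MOM, 2-O-allyl); ring B ester ← (3-hydroxy-4-methoxyphenyl)acetic acid (esterification, MOM).

**Route**

Step 1
Reactants: 1 methyl 2,4-dihydroxybenzoate
Product: 2 methyl 5-bromo-2,4-dihydroxybenzoate
Conditions: Br2 (1.0 equiv), AcOH, rt
Reagents that add atoms: bromine, BrBr
Why: Electrophilic aromatic bromination goes to C5, which is para to the 2-OH, ortho to the 4-OH and less hindered than C3, and one equivalent of Br2 stops at the monobromide.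

Step 2
Reactants: 2 methyl 5-bromo-2,4-dihydroxybenzoate
Product: 3 methyl 5-bromo-2-hydroxy-4-(methoxymethoxy)benzoate
Conditions: MOMCl (1.1 equiv), K2CO3, acetone, rt
Reagents that add atoms: chloromethyl methyl ether, COCCl
Why: Williamson-type O-alkylation is selective for the 4-OH because the 2-OH is hydrogen-bonded to the ester carbonyl and far less nucleophilic.

Step 3
Reactants: 3 methyl 5-bromo-2-hydroxy-4-(methoxymethoxy)benzoate
Product: 4 methyl 5-bromo-4-(methoxymethoxy)-2-(prop-2-en-1-yloxy)benzoate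
Conditions: allyl bromide, K2CO3, DMF, 60 °C
Reagents that add atoms: allyl bromide, C=CCBr
Why: Williamson ether synthesis under forcing conditions alkylates the chelated phenol and gives an allyl ether that can later be removed without touching the MOM groups.

Step 4
Reactants: 5 (3-hydroxy-4-methoxyphenyl)acetic acid
Product: 6 methyl (3-hydroxy-4-methoxyphenyl)acetate
Conditions: MeOH, H2SO4 (cat.), reflux
Reagents that add atoms: methanol, CO
Why: Fischer esterification is driven by excess methanol and leaves the phenol untouched.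

Step 5
Reactants: 6 methyl (3-hydroxy-4-methoxyphenyl)acetate
Product: 7 methyl [4-methoxy-3-(methoxymethoxy)phenyl]acetate
Conditions: MOMCl (1.2 equiv), K2CO3, acetone, reflux
Reagents that add atoms: chloromethyl methyl ether, COCCl
Why: Phenoxide O-alkylation (Williamson type) proceeds cleanly because carbonate does not enolise the ester.

Step 6
Reactants: 7 methyl [4-methoxy-3-(methoxymethoxy)phenyl]acetate; 4 methyl 5-bromo-4-(methoxymethoxy)-2-(prop-2-en-1-yloxy)benzoate
Product: 9 methyl 3-[5-bromo-4-(methoxymethoxy)-2-(prop-2-en-1-yloxy)phenyl]-2-[4-methoxy-3-(methoxymethoxy)phenyl]-3-oxopropanoate (racemic), via lithium enolate 8 (not isolated)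
Conditions: LiN(SiMe3)2 (2.2 equiv), THF, −78 °C; then 4, −78 °C → rt; then AcOH
Reagents that add atoms: none
Why: In this crossed Claisen condensation the fully preformed enolate cannot self-condense, it acylates on the non-enolisable benzoate, and the second equivalent of base deprotonates the β-keto ester to drive the reaction; the new stereocentre is racemic and is removed in step 7.

Step 7
Reactants: 9 methyl 3-[5-bromo-4-(methoxymethoxy)-2-(prop-2-en-1-yloxy)phenyl]-2-[4-methoxy-3-(methoxymethoxy)phenyl]-3-oxopropanoate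
Product: 10 1-[5-bromo-4-(methoxymethoxy)-2-(prop-2-en-1-yloxy)phenyl]-2-[4-methoxy-3-(methoxymethoxy)phenyl]ethan-1-one
Conditions: LiCl (2 equiv), H2O (2 equiv), DMSO, 130 °C, 2 h
Reagents that add atoms: none
Why: Krapcho dealkoxycarbonylation (chloride SN2 at the ester methyl, then loss of CO2) is neutral, so the MOM acetals, the allyl ether (too cool for aromatic Claisen rearrangement) and the aryl bromide survive.

Step 8
Reactants: 10 1-[5-bromo-4-(methoxymethoxy)-2-(prop-2-en-1-yloxy)phenyl]-2-[4-methoxy-3-(methoxymethoxy)phenyl]ethan-1-one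
Product: 11 1-[5-bromo-2-hydroxy-4-(methoxymethoxy)phenyl]-2-[4-methoxy-3-(methoxymethoxy)phenyl]ethan-1-one
Conditions: Pd(PPh3)4 (5 mol %), morpholine (3 equiv), THF, rt
Reagents that add atoms: none
Why: In this Tsuji–Trost deallylation zerovalent palladium ionises the allyl aryl ether and morpholine traps the π-allyl complex, while the electron-rich aryl bromide does not undergo oxidative addition at room temperature.

Step 9
Reactants: 11 1-[5-bromo-2-hydroxy-4-(methoxymethoxy)phenyl]-2-[4-methoxy-3-(methoxymethoxy)phenyl]ethan-1-one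
Product: 14 2-bromo-1-[5-bromo-2-hydroxy-4-(methoxymethoxy)phenyl]-2-[4-methoxy-3-(methoxymethoxy)phenyl]ethan-1-one (racemic; used crude), via bis-silyl enol ether 12 (not isolated), via silylated bromoketone 13 (not isolated)
Conditions: LiN(SiMe3)2 (2.3 equiv), Me3SiCl (2.6 equiv), THF, −78 → 0 °C; then NBS (1.05 equiv), THF, −78 °C; aqueous work-up at pH 5
Reagents that add atoms: N-bromosuccinimide, O=C1CCC(=O)N1Br
Why: Silyl enol ether bromination puts one bromine on the enol carbon under acid-free conditions that spare the MOM acetals and the electron-rich rings, and the aryl silyl ether falls off on work-up; the new stereocentre is racemic and is lost in step 10.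

Step 10
Reactants: 14 2-bromo-1-[5-bromo-2-hydroxy-4-(methoxymethoxy)phenyl]-2-[4-methoxy-3-(methoxymethoxy)phenyl]ethan-1-one
Product: 16 5-bromo-3-methoxy-6-(methoxymethoxy)-2-[4-methoxy-3-(methoxymethoxy)phenyl]-1-benzofuran, via benzofuranone 15 (not isolated)
Conditions: K2CO3 (3 equiv), degassed DMF, Ar, 0 °C → rt, 30 min; then Me2SO4 (1.5 equiv), rt
Reagents that add atoms: dimethyl sulfate, COS(=O)(=O)OC
Why: Intramolecular Williamson (5-exo-tet) closure gives the benzofuranone, whose potassium enolate is O-methylated by the hard electrophile in DMF because C-methylation would build a quaternary centre and forfeit the aromatic 2-arylbenzofuran; the stereocentre of 15 disappears.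

Step 11
Reactants: 16 5-bromo-3-methoxy-6-(methoxymethoxy)-2-[4-methoxy-3-(methoxymethoxy)phenyl]-1-benzofuran
Product: 18 3-methoxy-6-(methoxymethoxy)-2-[4-methoxy-3-(methoxymethoxy)phenyl]-5-(3-methylbut-2-en-1-yl)-1-benzofuran, via aryllithium 17 (not isolated)
Conditions: n-BuLi (1.1 equiv), THF, −78 °C; CuBr·SMe2 (20 mol %); prenyl bromide (1.5 equiv), −78 → 0 °C
Reagents that add atoms: prenyl bromide (1-bromo-3-methylbut-2-ene), CC(C)=CCBr
Why: Bromine–lithium exchange outruns any deprotonation at −78 °C, and copper-mediated allylic substitution at the primary carbon of prenyl bromide (SN2) gives the linear prenyl group.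

Step 12
Reactants: 18 3-methoxy-6-(methoxymethoxy)-2-[4-methoxy-3-(methoxymethoxy)phenyl]-5-(3-methylbut-2-en-1-yl)-1-benzofuran
Product: 19 2-(3-hydroxy-4-methoxyphenyl)-3-methoxy-5-(3-methylbut-2-en-1-yl)-1-benzofuran-6-ol (CNP0278880.0)
Conditions: HCl (cat., 1.25 M in MeOH), MeOH, 40 °C
Reagents that add atoms: none
Why: Acid-catalysed transacetalisation to dimethoxymethane frees both phenols under conditions mild enough for the prenyl alkene and the fully conjugated aromatic enol ether.

**Compound list**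
1 | methyl 2,4-dihydroxybenzoate | COC(=O)c1ccc(O)cc1O | starting material
2 | methyl 5-bromo-2,4-dihydroxybenzoate | COC(=O)c1cc(Br)c(O)cc1O | intermediate
3 | methyl 5-bromo-2-hydroxy-4-(methoxymethoxy)benzoate | COCOc1cc(O)c(cc1Br)C(=O)OC | intermediate
4 | methyl 5-bromo-4-(methoxymethoxy)-2-(prop-2-en-1-yloxy)benzoate | COCOc1cc(OCC=C)c(cc1Br)C(=O)OC | intermediate
5 | (3-hydroxy-4-methoxyphenyl)acetic acid | COc1ccc(CC(=O)O)cc1O | starting material
6 | methyl (3-hydroxy-4-methoxyphenyl)acetate | COC(=O)Cc1ccc(OC)c(O)c1 | intermediate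
7 | methyl [4-methoxy-3-(methoxymethoxy)phenyl]acetate | COCOc1cc(CC(=O)OC)ccc1OC | intermediate
8 | lithium enolate of 7 (not isolated) | COC(O[Li])=Cc1ccc(OC)c(OCOC)c1 | intermediate
9 | methyl 3-[5-bromo-4-(methoxymethoxy)-2-(prop-2-en-1-yloxy)phenyl]-2-[4-methoxy-3-(methoxymethoxy)phenyl]-3-oxopropanoate (racemic) | COC(=O)C(c1ccc(OC)c(OCOC)c1)C(=O)c1cc(Br)c(OCOC)cc1OCC=C | intermediate
10 | 1-[5-bromo-4-(methoxymethoxy)-2-(prop-2-en-1-yloxy)phenyl]-2-[4-methoxy-3-(methoxymethoxy)phenyl]ethan-1-one | C=CCOc1cc(OCOC)c(Br)cc1C(=O)Cc1ccc(OC)c(OCOC)c1 | intermediate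
11 | 1-[5-bromo-2-hydroxy-4-(methoxymethoxy)phenyl]-2-[4-methoxy-3-(methoxymethoxy)phenyl]ethan-1-one | COCOc1cc(O)c(cc1Br)C(=O)Cc1ccc(OC)c(OCOC)c1 | intermediate
12 | [(Z)-1-{5-bromo-4-(methoxymethoxy)-2-[(trimethylsilyl)oxy]phenyl}-2-[4-methoxy-3-(methoxymethoxy)phenyl]ethenyl]oxy(trimethyl)silane (not isolated; geometry of no consequence) | C[Si](C)(C)O/C(c1cc(Br)c(OCOC)cc1O[Si](C)(C)C)=C\c1ccc(OC)c(OCOC)c1 | intermediate
13 | 2-bromo-1-{5-bromo-4-(methoxymethoxy)-2-[(trimethylsilyl)oxy]phenyl}-2-[4-methoxy-3-(methoxymethoxy)phenyl]ethan-1-one (racemic, not isolated) | COCOc1cc(O[Si](C)(C)C)c(cc1Br)C(=O)C(Br)c1ccc(OC)c(OCOC)c1 | intermediate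
14 | 2-bromo-1-[5-bromo-2-hydroxy-4-(methoxymethoxy)phenyl]-2-[4-methoxy-3-(methoxymethoxy)phenyl]ethan-1-one (racemic) | COCOc1cc(O)c(cc1Br)C(=O)C(Br)c1ccc(OC)c(OCOC)c1 | intermediate
15 | 5-bromo-6-(methoxymethoxy)-2-[4-methoxy-3-(methoxymethoxy)phenyl]-1-benzofuran-3(2H)-one (racemic, not isolated) | COCOc1cc2OC(C(=O)c2cc1Br)c1ccc(OC)c(OCOC)c1 | intermediate
16 | 5-bromo-3-methoxy-6-(methoxymethoxy)-2-[4-methoxy-3-(methoxymethoxy)phenyl]-1-benzofuran | COCOc1cc2oc(c(OC)c2cc1Br)-c1ccc(OC)c(OCOC)c1 | intermediate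
17 | {3-methoxy-6-(methoxymethoxy)-2-[4-methoxy-3-(methoxymethoxy)phenyl]-1-benzofuran-5-yl}lithium (not isolated) | COCOc1cc2oc(c(OC)c2cc1[Li])-c1ccc(OC)c(OCOC)c1 | intermediate
18 | 3-methoxy-6-(methoxymethoxy)-2-[4-methoxy-3-(methoxymethoxy)phenyl]-5-(3-methylbut-2-en-1-yl)-1-benzofuran | COCOc1cc2oc(c(OC)c2cc1CC=C(C)C)-c1ccc(OC)c(OCOC)c1 | intermediate
19 | 2-(3-hydroxy-4-methoxyphenyl)-3-methoxy-5-(3-methylbut-2-en-1-yl)-1-benzofuran-6-ol | COc1ccc(-c2oc3cc(O)c(CC=C(C)C)cc3c2OC)cc1O | target

**Step count**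
Total: 12 steps. Longest linear sequence: 10 steps (1 → 2 → 3 → 4 → 9 → 10 → 11 → 14 → 16 → 18 → 19, that is steps 1–3 and 6–12).

**Three steps most likely to fail, each with a fallback**

Step 6 (crossed Claisen). The benzoate 4 is electron-rich and ortho-substituted, so it is a sluggish acyl acceptor and the enolate may decay before it reacts. The fallback sets out from 4 and returns at 9. Ester 4 is reduced with i-Bu2AlH (CH2Cl2, −78 °C) to [5-bromo-4-(methoxymethoxy)-2-(prop-2-en-1-yloxy)phenyl]methanol F1. F1 is oxidised with MnO2 (CH2Cl2, rt) to 5-bromo-4-(methoxymethoxy)-2-(prop-2-en-1-yloxy)benzaldehyde F2. Enolate 8 (from 7 and LiN(SiMe3)2, THF, −78 °C) is added to this much more electrophilic aldehyde in an intermolecular aldol addition, giving methyl 3-[5-bromo-4-(methoxymethoxy)-2-(prop-2-en-1-yloxy)phenyl]-3-hydroxy-2-[4-methoxy-3-(methoxymethoxy)phenyl]propanoate F3 as a mixture of racemic diastereomers. Dess–Martin periodinane with NaHCO3 (CH2Cl2, rt) oxidises F3 to β-keto ester 9, where both stereocentres cease to matter.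

Step 10 (ring closure and O-methylation). The enolate of 15 is ambident and air-sensitive, so C-methylation or oxidation at C2 could compete. The fallback sets out from 14 and returns at 16. Crude 14 is closed with NaOAc in degassed EtOH and benzofuranone 15 is isolated. 15 is then heated with HC(OMe)3 and p-TsOH (cat.) in MeOH at 60 °C; ketalisation and loss of methanol can only give the O-methyl enol ether. The acid also removes both MOM groups, giving 5-bromo-2-(3-hydroxy-4-methoxyphenyl)-3-methoxy-1-benzofuran-6-ol F4. Both phenols are re-protected with MOMCl and K2CO3 in acetone to give 16.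

Step 12 (final MOM removal). Brønsted acid could cyclise the ortho-prenyl phenol to a 2,2-dimethylchroman or hydrolyse the 3-methoxy enol ether. The fallback sets out from 18 and returns at 19. Treatment of 18 with Me3SiOTf and 2,2'-bipyridyl (CH2Cl2, 0 °C → rt) exchanges each aryl MOM group for a silyl group without free acid, giving {[3-methoxy-2-{4-methoxy-3-[(trimethylsilyl)oxy]phenyl}-5-(3-methylbut-2-en-1-yl)-1-benzofuran-6-yl]oxy}(trimethyl)silane F5. Brief K2CO3/MeOH at 0 °C desilylates F5 to 19.

**Further compounds**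
F1 | step 6 | [5-bromo-4-(methoxymethoxy)-2-(prop-2-en-1-yloxy)phenyl]methanol | COCOc1cc(OCC=C)c(CO)cc1Br
F2 | step 6 | 5-bromo-4-(methoxymethoxy)-2-(prop-2-en-1-yloxy)benzaldehyde | COCOc1cc(OCC=C)c(C=O)cc1Br
F3 | step 6 | methyl 3-[5-bromo-4-(methoxymethoxy)-2-(prop-2-en-1-yloxy)phenyl]-3-hydroxy-2-[4-methoxy-3-(methoxymethoxy)phenyl]propanoate (mixture of racemic diastereomers) | COC(=O)C(c1ccc(OC)c(OCOC)c1)C(O)c1cc(Br)c(OCOC)cc1OCC=C
F4 | step 10 | 5-bromo-2-(3-hydroxy-4-methoxyphenyl)-3-methoxy-1-benzofuran-6-ol | COc1ccc(-c2oc3cc(O)c(Br)cc3c2OC)cc1O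
F5 | step 12 | {[3-methoxy-2-{4-methoxy-3-[(trimethylsilyl)oxy]phenyl}-5-(3-methylbut-2-en-1-yl)-1-benzofuran-6-yl]oxy}(trimethyl)silane | COc1ccc(-c2oc3cc(O[Si](C)(C)C)c(CC=C(C)C)cc3c2OC)cc1O[Si](C)(C)C
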